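**Amounts charged.** The amounts in each flask, the earlier runs and the questions are these:

| flask | first end groups | second end groups | one-sided end groups | temperature | remark | time |
|---|---|---|---|---|---|---|
| maple | 0.21 M | 0.064 M | 0.0105 M | 15 °C | run made earlier |  |
| cedar | 0.21 M | 0.53 M | 0.0105 M | 59 °C | run made earlier |  |
| birch | 0.25 M | 0.21 M | 0.0105 M | 15 °C | run made earlier |  |
| Monday's | 0.21 M | 0.100 M | 0.0105 M | 75 °C |  | 2.5 h |
| Sunday's | 0.40 M | 0.210 M | 0.0300 M | 35 °C |  | 2.5 h |
| Thursday's | 0.15 M | 0.210 M | 0.0105 M | 35 °C |  | 2.5 h |
| Tuesday's | 0.21 M | 0.210 M | 0.0105 M | −5 °C |  | 2.5 h |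
| Saturday's | 0.21 M | 0.210 M | 0.0105 M | 35 °C |  | 2.5 h |
| Wednesday's | 0.21 M | 0.600 M | 0.0105 M | 35 °C |  | 2.5 h |

maple run (percent of the first end groups charged): time / h: links / % = 0.250: 3.2; 0.667: 6.9; 1.33: 9.5; 2.50: 11.5; 4.00: 10.2; 5.00: 9.3

cedar run (percent of the first end groups charged): time / min: links / % = 5.00: 59.1; 10.0: 65.2; 15.0: 68.0; 20.0: 68.0; 25.0: 68.5; 30.0: 68.8; 40.0: 68.8

birch run (percent of the first end groups charged): time / h: links / % = 0.417: 14.9; 1.00: 25.4; 2.50: 30.5; 4.00: 27.1; 5.00: 24.2

(each reading ± 0.5 percentage points)

- the flasks by amount of links, in percent of the first end groups charged, highest first, at 2.5 h (Monday's / Sunday's / Thursday's / Tuesday's / Saturday's / Wednesday's)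
- the same order at 15 min (Monday's / Sunday's / Thursday's / Tuesday's / Saturday's / Wednesday's)
- the amount of links, in percent of the first end groups charged of the flask you put first, at 2.5 h
- the amount of links, in percent of the first end groups charged of the flask you put last, at 2.5 h

- the numbers in the tables scatter by 0.5 percentage points (one standard deviation)

**Free ratio.** A link takes one first and one second end group. This reckoning assumes that each one-sided end group removes one first end group at once, leaving c(first end groups) − c(one-sided end groups) for links. The quantity to watch is then the free ratio, c(second end groups) / [c(first end groups) − c(one-sided end groups)], which for Monday's is 0.501.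

**Second end groups.** By hand, raising this charge raises the ratio, and below one, at one temperature and reading time, the links should rise in step. The maple run, with ratio 0.321, reads 11.5% at 2.50 h, and the birch run, with 0.877, reads 30.5% at 2.50 h. Per unit of ratio these readings give 35.8% and 34.8%. Wednesday's stands at 3.01 and Saturday's at 1.05.

**Other charges.** Against Saturday's, less first end groups lifts Thursday's to 1.51, while Sunday's larger charges of first and one-sided end groups bring it down to 0.568, still above Monday's.

**Temperature, time.** The maple run falls to 9.3% by 5.00 h, so the reading time matters, while the cedar run at 59 °C already reads 68.0% at 15.0 min. By the ratio, with temperature set aside, this reckoning ranks Wednesday's, Thursday's, Saturday's, Sunday's, Monday's. It expects Tuesday's, the coldest flask, last at 15 min, and leaves its place at 2.5 h open.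

**The forecast.** It gives Wednesday's > Thursday's > Saturday's > Sunday's > Monday's > Tuesday's at 2.5 h and Wednesday's > Thursday's > Saturday's > Sunday's > Monday's > Tuesday's at 15 min, with 73% for the first flask and 16% for the last, holding that “the plateau looks like activity being lost”.

**The result.** At 2.5 h the order is Wednesday's > Thursday's > Saturday's > Sunday's > Tuesday's > Monday's, and at 15 min it is Wednesday's > Thursday's > Saturday's > Sunday's > Monday's > Tuesday's. Wednesday's gives 54.5% against the forecast's 73%, and Monday's gives 13.5%, below Tuesday's 16.4%.

    first end groups + one-sided end groups → capped ends (k = 0.0498 M⁻¹ s⁻¹, Ea = 46.0 kJ mol⁻¹)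
    first end groups + second end groups → links (k = 0.00297 M⁻¹ s⁻¹, Ea = 56.0 kJ mol⁻¹)
    second end groups → decomposed reagent (k = 1.67 × 10⁻⁴ s⁻¹, Ea = 96.0 kJ mol⁻¹)
    links ⇌ isomer of the product (K = 0.621, k = 8.59 × 10⁻⁴ s⁻¹, Ea = 87.0 kJ mol⁻¹, ΔH = −87.0 kJ mol⁻¹)
    2 first end groups → homo dimer (k = 5.37 × 10⁻⁴ M⁻¹ s⁻¹, Ea = 80.0 kJ mol⁻¹)
    (constants at 35 °C)

**A neighbour.** Monday's free ratio of 0.501 lies below one, and its links amount to 28.4% of the second end groups charged. A neighbour of Monday's with 0.17 M of second end groups has a free ratio of 0.852, still below one, and the same share predicts 23.0% of links. That neighbour gives 22.1%, with 0% of its second end groups, the limiting reagent, left.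

The runs come from a simulation with made-up constants, and the scatter is random.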